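All runs come from a simulation from invented constants; scatter was added.

The substrate turns into an intermediate. On the list of suspects, the second nucleophile captures that intermediate as the other capture product, and the first nucleophile, dissolving from its solid, captures it as the target.

| setting | noon | autumn | winter | spring | delta | alpha | beta | eta |
|---|---|---|---|---|---|---|---|---|
| substrate | 0.20 M | 0.13 M | 0.30 M | 0.20 M | 0.20 M | 0.20 M (fed, over 15 min) | 0.20 M | 0.20 M |
| second nucleophile | 0.22 M | 0.22 M | 0.22 M | 0.22 M | 0.220 M | 0.220 M | 0.220 M (fed, over 15 min) | 0.220 M (fed, over 1.5 min) |
| solid first nucleophile | 0.50 M | 0.50 M | 0.50 M | 0.75 M | 0.500 M | 0.500 M | 0.500 M | 0.500 M |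
| remark | run made earlier | run made earlier | run made earlier | run made earlier | everything together at the start | all else is in the flask from the start; the feed brings no volume worth counting | all else is in the flask from the start; the feed brings no volume worth counting | all else is in the flask from the start; the feed brings no volume worth counting |
| time |  |  |  |  | 40 min | 40 min | 40 min | 40 min |

| run | time / min | other capture product / % | target / % | substrate / % |
|---|---|---|---|---|
| noon | 2.00 | 32.7 | 8.9 | 52.1 |
| noon | 4.00 | 49.4 | 21.6 | 26.3 |
| noon | 10.0 | 56.5 | 37.7 | 3.4 |
| noon | 25.0 | 59.1 | 40.4 | 0 |
| autumn | 2.50 | 39.8 | 14.7 | 43.9 |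
| autumn | 6.00 | 55.1 | 29.0 | 12.7 |
| autumn | 15.0 | 60.3 | 38.8 | 1.2 |
| autumn | 30.0 | 59.3 | 38.8 | 0 |
| winter | 2.50 | 37.2 | 12.6 | 44.0 |
| winter | 6.00 | 52.6 | 31.8 | 16.0 |
| winter | 15.0 | 55.1 | 45.1 | 0 |
| winter | 30.0 | 55.5 | 44.7 | 1.9 |
| spring | 2.50 | 39.0 | 12.8 | 46.1 |
| spring | 6.00 | 54.0 | 31.9 | 13.7 |
| spring | 15.0 | 57.7 | 38.9 | 0.4 |
| spring | 30.0 | 59.5 | 41.6 | 1.1 |

(standard deviation of a reading: 1 percentage point)

- given per volume of solution although it is solid: solid first nucleophile
- on the list of suspects stand: substrate -> intermediate; first nucleophile + intermediate -> target; second nucleophile + intermediate -> other capture product; solid first nucleophile <-> first nucleophile; first nucleophile -> decomposition product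
- at the start none of the solid first nucleophile is in solution

* which flask leads in amount of other capture product, in percent of the substrate charged ("all alike" within 1.5 percentage points) (delta / alpha / beta / eta / all alike)
* how much other capture product is there at the end, in percent of the substrate charged: delta
* how much other capture product is there at the end, in percent of the substrate charged: alpha
* how much other capture product is there at the end, in percent of the substrate charged: beta
* how much other capture product is there at the end, in percent of the substrate charged: eta

In noon the substrate falls from 52.1% to 26.3% of its charge in 2.00 min, which gives a life of 2.93 min. I carry this substrate life, the first-order time for a fall by the factor e, as the clock for every setting. Autumn and winter, with other charges, read 2.82 min and 3.46 min.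

Take the solid first. By hand, more of it should mean more target, yet spring ends at 59.5% of other capture product against noon's 59.1%, a gap smaller than the scatter. Next comes the substrate charge. By hand, a larger charge draws the second nucleophile down further, and winter does end lower than autumn, at 55.5% against 59.3%.

Timing remains. In noon the ratio of other capture product to target, the selectivity, reads 3.67 at the first reading but 0.441 over the gain from the second reading to the third, so early intermediate favours other capture. Delta repeats noon's charges, so I expect about 59.1%. Eta's feed lasts 0.513 lives, which is shorter than one life, so I put eta slightly under delta. The slow feeds last 5.13 lives. Alpha's substrate therefore reaches the flask late, and I put it well below. After one life in beta, 19.5% of the second nucleophile is in, so I put beta lowest.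

The forecast also names delta, with 59% for delta, 42% for alpha, 25% for beta and 58% for eta: “The rising dissolved nucleophile therefore decides the split, and the other capture is strongest early.”

The flasks end at 59.0% for delta, 42.9% for alpha, 24.2% for beta and 56.7% for eta.

    substrate → intermediate (k = 0.00540 /s)
    first nucleophile + intermediate → target (k = 0.540 /M/s)
    second nucleophile + intermediate → other capture product (k = 0.330 /M/s)
    solid first nucleophile ⇌ first nucleophile, rate k4*(cs4 - [first nucleophile]) while solid is left; crystals form when [first nucleophile] > cs4 (solubility = 0.190 M, k = 0.00410 /s)
    first nucleophile → decomposition product (k = 5.00 × 10⁻⁶ /s)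

In delta the substrate's half-life at 4.11 min is 2.1 min, shorter than the 4.11 min by which half of the dissolution's turnover is done, and that time is 1.40 of the substrate lives as read off noon, a reading with its scatter. In delta half of the other capture turnover is done by 1.65 min. Eta, fed within 0.513 of those read lives, ends 2.3 percentage points below delta. Beta's other capture product moves by 5 points at a second nucleophile charge of 0.287 M.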